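**Retrosynthetic overview**
1. Target 36 comes from desilylation of 35. The Cf carbinol is set by CBS reduction of enone 34, and the seven-membered ring is closed last (Cf–Cg) by intramolecular NiCl2/CrCl2 coupling of enol triflate–aldehyde 31.
2. The key fragment union is the Cb–Cc bond: an intermolecular CrCl2-mediated Nozaki–Hiyama allylation of aldehyde 23 with cyclopentenylmethyl bromide 8. It creates the exocyclic methylene, Cb and Cc in one step.
3. Bromide 8 comes from (R)-4-silyloxycyclopentenone 1 by vinyl conjugate addition/elimination, Baylis–Hillman hydroxymethylation and Luche reduction (Cj–O cis to the Ch substituent).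
4. Aldehyde 23 comes from cis-lactone 16 (Brown Z-crotylation of 4-methylpent-3-enal, hydroboration, lactonisation), alkylated trans to its methyl group to set Cd.
5. Ring order: the five-membered ring comes from the chiral pool first; the seven-membered ring is formed last.

Assumption and labels: 1, 9 and all reagents are bought; ring atoms follow the target SMILES from its second atom: Ca (five-ring C=CH2), Cb, Cc (CHOH), Cd (bears the side chain), Ce, Cf (CHOH), Cg (seven-ring C=CH2), Ch, Ci, Cj (five-ring CHOH).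

**Route**

Step 1
Reactants: 1 (R)-4-[(tert-butyldimethylsilyl)oxy]cyclopent-2-en-1-one
Product: 3 (3S,4R)-4-[(tert-butyldimethylsilyl)oxy]-3-ethenylcyclopentan-1-one, via trimethylsilyl enol ether 2 (not isolated)
Conditions: CH2=CHMgBr, CuBr·SMe2 (10 mol %), Me3SiCl, THF, −78 °C; then 1 M HCl, 0 °C
Reagents that add atoms: vinylmagnesium bromide (C=C[Mg]Br)
Why: Copper-catalysed, silyl-chloride-accelerated conjugate addition delivers the vinyl group trans to the bulky silyloxy group, which fixes Ch; brief acid cleaves the enol silane.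

Step 2
Reactants: 3 (3S,4R)-4-[(tert-butyldimethylsilyl)oxy]-3-ethenylcyclopentan-1-one
Product: 4 (S)-4-ethenylcyclopent-2-en-1-one
Conditions: DBU, CH2Cl2, 0 °C
Reagents that add atoms: none
Why: E1cB β-elimination of the silanol transposes the enone so that the old carbonyl becomes the future Cj, and the Ch stereocentre is not touched.

Step 3
Reactants: 4 (S)-4-ethenylcyclopent-2-en-1-one
Product: 5 (S)-4-ethenyl-2-(hydroxymethyl)cyclopent-2-en-1-one
Conditions: 37 % aq. HCHO, imidazole (20 mol %), THF–H2O 1:1, rt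
Reagents that add atoms: formaldehyde (C=O)
Why: Morita–Baylis–Hillman reaction puts the hydroxymethyl carbon on the enone α-carbon (future Ca) under weakly basic conditions.

Step 4
Reactants: 5 (S)-4-ethenyl-2-(hydroxymethyl)cyclopent-2-en-1-one
Product: 6 (1S,4S)-4-ethenyl-2-(hydroxymethyl)cyclopent-2-en-1-ol
Conditions: NaBH4, CeCl3·7H2O, MeOH, −78 °C
Reagents that add atoms: none
Why: Luche 1,2-reduction; hydride attacks the face anti to the Ch vinyl group, giving the cis-1,4 alcohol and so setting Cj.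

Step 5
Reactants: 6 (1S,4S)-4-ethenyl-2-(hydroxymethyl)cyclopent-2-en-1-ol
Product: 7 (1S,4S)-2-(bromomethyl)-4-ethenylcyclopent-2-en-1-ol
Conditions: CBr4 (1.05 equiv), PPh3 (1.1 equiv), CH2Cl2, −40 → −20 °C
Reagents that add atoms: carbon tetrabromide (BrC(Br)(Br)Br)
Why: Appel bromination is selective for the unhindered primary allylic hydroxyl over the secondary one at low temperature.

Step 6
Reactants: 7 (1S,4S)-2-(bromomethyl)-4-ethenylcyclopent-2-en-1-ol
Product: 8 {[(1S,4S)-2-(bromomethyl)-4-ethenylcyclopent-2-en-1-yl]oxy}(tert-butyl)dimethylsilane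
Conditions: TBSOTf, 2,6-lutidine, CH2Cl2, −78 °C
Reagents that add atoms: tert-butyldimethylsilyl triflate (CC(C)(C)[Si](C)(C)OS(=O)(=O)C(F)(F)F)
Why: Fast silylation of the secondary allylic alcohol with a non-nucleophilic base leaves the allylic bromide intact.

Step 7
Reactants: 9 4-methylpent-3-en-1-ol
Product: 10 4-methylpent-3-enal
Conditions: TEMPO (10 mol %), PhI(OAc)2, CH2Cl2, rt; used as a solution
Reagents that add atoms: none
Why: TEMPO/PhI(OAc)2 oxidation stops at the aldehyde and is mild enough to avoid conjugation of the β,γ-double bond.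

Step 8
Reactants: 10 4-methylpent-3-enal
Product: 12 (3S,4S)-3,7-dimethylocta-1,6-dien-4-ol, via dialkylborinate ester 11 (not isolated)
Conditions: cis-2-butene, n-BuLi, KOt-Bu, THF, −78 → −45 °C; (+)-Ipc2BOMe, −78 °C; BF3·OEt2; 10, −78 °C; then NaOH, H2O2, rt
Reagents that add atoms: cis-2-butene (C/C=C\C)
Why: Brown crotylboration; the Z-crotylborane reacts through a closed chair transition state to give the syn adduct, and the isopinocampheyl groups derived from (−)-α-pinene direct attack to the Re face, setting both side-chain centres.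

Step 9
Reactants: 12 (3S,4S)-3,7-dimethylocta-1,6-dien-4-ol
Product: 14 (3S,4S)-3,7-dimethyloct-6-ene-1,4-diol, via B-alkyl-9-BBN adduct 13 (not isolated)
Conditions: 9-BBN (1.5 equiv), THF, 0 °C → rt; then NaOH, H2O2, 0 °C
Reagents that add atoms: hydrogen peroxide (OO)
Why: 9-BBN hydroborates only the monosubstituted alkene (anti-Markovnikov) and leaves the trisubstituted prenyl alkene alone.

Step 10
Reactants: 14 (3S,4S)-3,7-dimethyloct-6-ene-1,4-diol
Product: 16 (4S,5S)-4-methyl-5-(3-methylbut-2-en-1-yl)oxolan-2-one, via lactol 15 (not isolated)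
Conditions: TEMPO (20 mol %), PhI(OAc)2 (2.5 equiv), CH2Cl2, rt
Reagents that add atoms: none
Why: TEMPO-catalysed oxidative lactonisation; the primary alcohol is oxidised selectively, the lactol closes and is oxidised to the cis-lactone.

Step 11
Reactants: 16 (4S,5S)-4-methyl-5-(3-methylbut-2-en-1-yl)oxolan-2-one
Product: 18 (3S,4S,5S)-3-{2-[(tert-butyldimethylsilyl)oxy]ethyl}-4-methyl-5-(3-methylbut-2-en-1-yl)oxolan-2-one, via lithium enolate 17 (not isolated)
Conditions: LiN(i-Pr)2, THF, −78 °C; ICH2CH2OTBS, HMPA, −78 → −20 °C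
Reagents that add atoms: tert-butyl(2-iodoethoxy)dimethylsilane (CC(C)(C)[Si](C)(C)OCCI)
Why: Lactone enolate alkylation occurs anti to the adjacent methyl group (both ring substituents block the same face), which sets Cd trans to the methyl group.

Step 12
Reactants: 18 (3S,4S,5S)-3-{2-[(tert-butyldimethylsilyl)oxy]ethyl}-4-methyl-5-(3-methylbut-2-en-1-yl)oxolan-2-one
Product: 19 (2S,3S,4S)-2-{2-[(tert-butyldimethylsilyl)oxy]ethyl}-3,7-dimethyloct-6-ene-1,4-diol
Conditions: LiAlH4, THF, 0 °C
Reagents that add atoms: none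
Why: Irreversible hydride reduction opens the lactone to the diol without touching the stereocentres.

Step 13
Reactants: 19 (2S,3S,4S)-2-{2-[(tert-butyldimethylsilyl)oxy]ethyl}-3,7-dimethyloct-6-ene-1,4-diol
Product: 20 1-O-triethylsilyl ether of 19
Conditions: Et3SiCl (1.05 equiv), imidazole, CH2Cl2, −40 °C
Reagents that add atoms: chlorotriethylsilane (CC[Si](Cl)(CC)CC)
Why: The primary hydroxyl is silylated much faster than the hindered secondary one.

Step 14
Reactants: 20 1-O-triethylsilyl ether of 19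
Product: 21 4-O-acetate of 20
Conditions: Ac2O, DMAP (cat.), pyridine, rt
Reagents that add atoms: acetic anhydride (CC(=O)OC(C)=O)
Why: DMAP-catalysed acetylation installs the target's only ester on the free secondary hydroxyl.

Step 15
Reactants: 21 4-O-acetate of 20
Product: 23 (2S,3S,4S)-4-acetoxy-2-{2-[(tert-butyldimethylsilyl)oxy]ethyl}-3,7-dimethyloct-6-enal, via alkoxysulfonium chloride 22 (not isolated)
Conditions: (COCl)2, DMSO, CH2Cl2, −78 → −40 °C; then Et3N, −78 → 0 °C
Reagents that add atoms: none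
Why: Under Swern conditions the primary triethylsilyl ether is cleaved in situ and oxidised to the aldehyde, while the primary TBS ether and the acetate survive.

Step 16
Reactants: 8 {[(1S,4S)-2-(bromomethyl)-4-ethenylcyclopent-2-en-1-yl]oxy}(tert-butyl)dimethylsilane; 23 (2S,3S,4S)-4-acetoxy-2-{2-[(tert-butyldimethylsilyl)oxy]ethyl}-3,7-dimethyloct-6-enal
Product: 25 Cc-hydroxy coupling product (2-methylidenecyclopentane carrying Cj-OTBS, Ch-vinyl and at Cb the CH(OH) chain of 23), via allylchromium dichloride 24 (not isolated)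
Conditions: CrCl2 (4 equiv), THF, 0 °C → rt; aqueous work-up
Reagents that add atoms: none
Why: Nozaki–Hiyama allylation; the allylchromium (trivalent chromium) reacts at its ring γ-carbon on the face anti to the vinyl and silyloxy groups through a Zimmerman–Traxler chair (anti adduct), and Felkin–Anh control by Cd of the aldehyde is matched, so the exocyclic methylene, Cb and Cc form together.

Step 17
Reactants: 25 Cc-hydroxy coupling product
Product: 26 Cc-O-TBS ether of 25
Conditions: TBSOTf, 2,6-lutidine, CH2Cl2, −78 → 0 °C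
Reagents that add atoms: tert-butyldimethylsilyl triflate (CC(C)(C)[Si](C)(C)OS(=O)(=O)C(F)(F)F)
Why: The silyl triflate protects even this hindered secondary alcohol and so prevents oxypalladation and lactol formation later.

Step 18
Reactants: 26 Cc-O-TBS ether of 25
Product: 27 methyl ketone (Ch-acetyl compound)
Conditions: PdCl2 (15 mol %), CuCl, O2 (1 atm), DMF–H2O 7:1, rt
Reagents that add atoms: water (O)
Why: Tsuji–Wacker oxidation converts only the monosubstituted vinyl group into the methyl ketone; the 1,1-disubstituted and trisubstituted alkenes do not react.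

Step 19
Reactants: 27 methyl ketone (Ch-acetyl compound)
Product: 29 enol triflate of 27, via potassium enolate 28 (not isolated)
Conditions: KN(SiMe3)2 (1.05 equiv), THF, −78 °C; PhNTf2, −78 → −20 °C
Reagents that add atoms: N-phenylbis(trifluoromethanesulfonimide) (O=S(=O)(N(c1ccccc1)S(=O)(=O)C(F)(F)F)C(F)(F)F)
Why: Kinetic deprotonation at the methyl group (not at the hindered Ch methine or the less acidic acetate) and O-triflation give the 1,1-disubstituted alkenyl triflate that becomes Cg=CH2.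

Step 20
Reactants: 29 enol triflate of 27
Product: 30 primary alcohol (Cf-OH) from 29
Conditions: HF·pyridine, pyridine, THF, 0 °C
Reagents that add atoms: none
Why: Buffered HF·pyridine removes the primary TBS ether much faster than the two secondary ones.

Step 21
Reactants: 30 primary alcohol (Cf-OH) from 29
Product: 31 aldehyde (Cf=O) from 30
Conditions: Dess–Martin periodinane, pyridine, CH2Cl2, 0 °C → rt
Reagents that add atoms: none
Why: Mild periodinane oxidation gives the aldehyde without touching the triflate, acetate or alkenes.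

Step 22
Reactants: 31 aldehyde (Cf=O) from 30
Product: 33 Cf-epimeric bicyclic allylic alcohols, via alkenylchromium dichloride 32 (not isolated)
Conditions: CrCl2 (8 equiv), NiCl2 (2 mol %), DMF, 0.005 M, rt
Reagents that add atoms: none
Why: Nozaki–Hiyama–Kishi reaction; nickel-catalysed activation of the enol triflate, transfer to chromium and aldehyde-selective addition close the seven-membered ring and give the 2-methylene-1-ol motif, with Cf formed as a mixture that converges in steps 23 and 24.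

Step 23
Reactants: 33 Cf-epimeric bicyclic allylic alcohols
Product: 34 bicyclic α-methylene ketone (Cf=O)
Conditions: Dess–Martin periodinane, pyridine, CH2Cl2, 0 °C
Reagents that add atoms: none
Why: Both epimers are oxidised to the same enone, so the outcome no longer depends on the selectivity of the ring closure.

Step 24
Reactants: 34 bicyclic α-methylene ketone (Cf=O)
Product: 35 (Cf R)-allylic alcohol bis-TBS ether
Conditions: (S)-2-methyl-CBS-oxazaborolidine (30 mol %), catecholborane, toluene, −78 °C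
Reagents that add atoms: none
Why: Corey–Bakshi–Shibata reduction; with the alkenyl carbon Cg as the large group the (S)-catalyst delivers hydride to give the R carbinol at Cf (same sense as acetophenone to (R)-1-phenylethanol), and catecholborane gives clean 1,2-reduction.

Step 25
Reactants: 35 (Cf R)-allylic alcohol bis-TBS ether
Product: 36 target CNP0210891.3
Conditions: HF·pyridine, THF, 0 °C → rt
Reagents that add atoms: none
Why: Acidic fluoride removes both secondary TBS ethers without cleaving or migrating the acetate.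

**Compound list**
1 | (R)-4-[(tert-butyldimethylsilyl)oxy]cyclopent-2-en-1-one | O=C1C[C@@H](O[Si](C)(C)C(C)(C)C)C=C1 | starting material
2 | trimethylsilyl enol ether of 3 | C[Si](C)(C)OC1=C[C@@H](C=C)[C@H](O[Si](C)(C)C(C)(C)C)C1 | intermediate (not isolated)
3 | (3S,4R)-4-[(tert-butyldimethylsilyl)oxy]-3-ethenylcyclopentan-1-one | O=C1C[C@@H](O[Si](C)(C)C(C)(C)C)[C@H](C=C)C1 | intermediate
4 | (S)-4-ethenylcyclopent-2-en-1-one | O=C1C=C[C@H](C=C)C1 | intermediate
5 | (S)-4-ethenyl-2-(hydroxymethyl)cyclopent-2-en-1-one | O=C1C(CO)=C[C@H](C=C)C1 | intermediate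
6 | (1S,4S)-4-ethenyl-2-(hydroxymethyl)cyclopent-2-en-1-ol | OCC1=C[C@H](C=C)C[C@@H]1O | intermediate
7 | (1S,4S)-2-(bromomethyl)-4-ethenylcyclopent-2-en-1-ol | BrCC1=C[C@H](C=C)C[C@@H]1O | intermediate
8 | {[(1S,4S)-2-(bromomethyl)-4-ethenylcyclopent-2-en-1-yl]oxy}(tert-butyl)dimethylsilane | BrCC1=C[C@H](C=C)C[C@@H]1O[Si](C)(C)C(C)(C)C | intermediate
9 | 4-methylpent-3-en-1-ol | CC(C)=CCCO | starting material
10 | 4-methylpent-3-enal | CC(C)=CCC=O | intermediate
11 | bis(isopinocampheyl)borinate ester of 12 | C=C[C@H](C)[C@H](CC=C(C)C)OB([C@H]1C[C@H]2C[C@@H]([C@@H]1C)C2(C)C)[C@H]1C[C@H]2C[C@@H]([C@@H]1C)C2(C)C | intermediate (not isolated)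
12 | (3S,4S)-3,7-dimethylocta-1,6-dien-4-ol | C=C[C@H](C)[C@H](CC=C(C)C)O | intermediate
13 | B-alkyl-9-BBN adduct of 12 (boron on C1) | C(CB1C2CCCC1CCC2)[C@H](C)[C@H](CC=C(C)C)O | intermediate (not isolated)
14 | (3S,4S)-3,7-dimethyloct-6-ene-1,4-diol | OCC[C@H](C)[C@H](CC=C(C)C)O | intermediate
15 | (4S,5S)-4-methyl-5-(3-methylbut-2-en-1-yl)oxolan-2-ol (lactol, both anomers) | OC1C[C@H](C)[C@H](CC=C(C)C)O1 | intermediate (not isolated)
16 | (4S,5S)-4-methyl-5-(3-methylbut-2-en-1-yl)oxolan-2-one | O=C1C[C@H](C)[C@H](CC=C(C)C)O1 | intermediate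
17 | lithium enolate of 16 | [Li+].[O-]C1=C[C@H](C)[C@H](CC=C(C)C)O1 | intermediate (not isolated)
18 | (3S,4S,5S)-3-{2-[(tert-butyldimethylsilyl)oxy]ethyl}-4-methyl-5-(3-methylbut-2-en-1-yl)oxolan-2-one | O=C1[C@@H](CCO[Si](C)(C)C(C)(C)C)[C@H](C)[C@H](CC=C(C)C)O1 | intermediate
19 | (2S,3S,4S)-2-{2-[(tert-butyldimethylsilyl)oxy]ethyl}-3,7-dimethyloct-6-ene-1,4-diol | OC[C@H]([C@H](C)[C@H](CC=C(C)C)O)CCO[Si](C)(C)C(C)(C)C | intermediate
20 | 1-O-triethylsilyl ether of 19 | CC[Si](CC)(CC)OC[C@H]([C@H](C)[C@H](CC=C(C)C)O)CCO[Si](C)(C)C(C)(C)C | intermediate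
21 | 4-O-acetate of 20 | CC[Si](CC)(CC)OC[C@H]([C@H](C)[C@H](CC=C(C)C)OC(C)=O)CCO[Si](C)(C)C(C)(C)C | intermediate
22 | alkoxydimethylsulfonium chloride from 21 | C[S+](C)OC[C@H]([C@H](C)[C@H](CC=C(C)C)OC(C)=O)CCO[Si](C)(C)C(C)(C)C.[Cl-] | intermediate (not isolated)
23 | (2S,3S,4S)-4-acetoxy-2-{2-[(tert-butyldimethylsilyl)oxy]ethyl}-3,7-dimethyloct-6-enal | O=C[C@H]([C@H](C)[C@H](CC=C(C)C)OC(C)=O)CCO[Si](C)(C)C(C)(C)C | intermediate
24 | allylchromium dichloride from 8 | Cl[Cr](Cl)CC1=C[C@H](C=C)C[C@@H]1O[Si](C)(C)C(C)(C)C | intermediate (not isolated)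
25 | Cc-hydroxy coupling product | C=C1[C@@H]([C@H](O)[C@H]([C@H](C)[C@H](CC=C(C)C)OC(C)=O)CCO[Si](C)(C)C(C)(C)C)[C@H](C=C)C[C@@H]1O[Si](C)(C)C(C)(C)C | intermediate
26 | Cc-O-TBS ether of 25 | C=C1[C@@H]([C@H](O[Si](C)(C)C(C)(C)C)[C@H]([C@H](C)[C@H](CC=C(C)C)OC(C)=O)CCO[Si](C)(C)C(C)(C)C)[C@H](C=C)C[C@@H]1O[Si](C)(C)C(C)(C)C | intermediate
27 | methyl ketone (Ch-acetyl compound) | C=C1[C@@H]([C@H](O[Si](C)(C)C(C)(C)C)[C@H]([C@H](C)[C@H](CC=C(C)C)OC(C)=O)CCO[Si](C)(C)C(C)(C)C)[C@H](C(C)=O)C[C@@H]1O[Si](C)(C)C(C)(C)C | intermediate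
28 | potassium enolate of 27 | C=C1[C@@H]([C@H](O[Si](C)(C)C(C)(C)C)[C@H]([C@H](C)[C@H](CC=C(C)C)OC(C)=O)CCO[Si](C)(C)C(C)(C)C)[C@H](C(=C)[O-])C[C@@H]1O[Si](C)(C)C(C)(C)C.[K+] | intermediate (not isolated)
29 | enol triflate of 27 | C=C1[C@@H]([C@H](O[Si](C)(C)C(C)(C)C)[C@H]([C@H](C)[C@H](CC=C(C)C)OC(C)=O)CCO[Si](C)(C)C(C)(C)C)[C@H](C(=C)OS(=O)(=O)C(F)(F)F)C[C@@H]1O[Si](C)(C)C(C)(C)C | intermediate
30 | primary alcohol (Cf-OH) from 29 | C=C1[C@@H]([C@H](O[Si](C)(C)C(C)(C)C)[C@H]([C@H](C)[C@H](CC=C(C)C)OC(C)=O)CCO)[C@H](C(=C)OS(=O)(=O)C(F)(F)F)C[C@@H]1O[Si](C)(C)C(C)(C)C | intermediate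
31 | aldehyde (Cf=O) from 30 | C=C1[C@@H]([C@H](O[Si](C)(C)C(C)(C)C)[C@H]([C@H](C)[C@H](CC=C(C)C)OC(C)=O)CC=O)[C@H](C(=C)OS(=O)(=O)C(F)(F)F)C[C@@H]1O[Si](C)(C)C(C)(C)C | intermediate
32 | alkenylchromium dichloride from 31 | C=C1[C@@H]([C@H](O[Si](C)(C)C(C)(C)C)[C@H]([C@H](C)[C@H](CC=C(C)C)OC(C)=O)CC=O)[C@H](C(=C)[Cr](Cl)Cl)C[C@@H]1O[Si](C)(C)C(C)(C)C | intermediate (not isolated)
33 | Cf-epimeric bicyclic allylic alcohols | C=C1[C@H]2[C@H](O[Si](C)(C)C(C)(C)C)[C@H]([C@H](C)[C@H](CC=C(C)C)OC(C)=O)CC(O)C(=C)[C@@H]2C[C@@H]1O[Si](C)(C)C(C)(C)C | intermediate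
34 | bicyclic α-methylene ketone (Cf=O) | C=C1[C@H]2[C@H](O[Si](C)(C)C(C)(C)C)[C@H]([C@H](C)[C@H](CC=C(C)C)OC(C)=O)CC(=O)C(=C)[C@@H]2C[C@@H]1O[Si](C)(C)C(C)(C)C | intermediate
35 | (Cf R)-allylic alcohol bis-TBS ether | C=C1[C@H]2[C@H](O[Si](C)(C)C(C)(C)C)[C@H]([C@H](C)[C@H](CC=C(C)C)OC(C)=O)C[C@@H](O)C(=C)[C@@H]2C[C@@H]1O[Si](C)(C)C(C)(C)C | intermediate
36 | target CNP0210891.3 (trans-fused bis-exomethylene hydroazulene triol monoacetate) | C=C1[C@H]2[C@H](O)[C@H]([C@H](C)[C@H](CC=C(C)C)OC(C)=O)C[C@@H](O)C(=C)[C@@H]2C[C@@H]1O | target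

**Count**
Total steps: 25 (bromide 8: 6 steps; aldehyde 23: 9 steps; coupling: 1; completion: 9).
Longest linear sequence: 19 steps (9 → 36, steps 7–25).

**Steps most likely to fail, with fallbacks**

Step 3. The γ-hydrogen of 4 is both allylic and vinylogous to the ketone, so the amine-catalysed Baylis–Hillman reaction may be accompanied by double-bond migration or racemisation. The fallback sets out from 4 and comes back at 6. Iodine and pyridine in CH2Cl2 at 0 °C give (S)-4-ethenyl-2-iodocyclopent-2-en-1-one F1. Luche reduction (NaBH4, CeCl3·7H2O, MeOH, −78 °C) then gives (1S,4S)-4-ethenyl-2-iodocyclopent-2-en-1-ol F2. A Stille coupling of F2 with (tributylstannyl)methanol (Pd(PPh3)4, zerovalent palladium, dioxane, 90 °C) brings in the hydroxymethyl group by cross-coupling instead of aldol chemistry and delivers diol 6.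

Step 16. The chromium allylation may give modest facial selectivity at Cc or reductive homocoupling of 8. The fallback sets out from 8 (with 23) and comes back at 25. Borylation of 8 with B2pin2 and Pd2(dba)3 (cat.) in toluene at 50 °C gives tert-butyl{[(1S,4S)-4-ethenyl-2-[(4,4,5,5-tetramethyl-1,3,2-dioxaborolan-2-yl)methyl]cyclopent-2-en-1-yl]oxy}dimethylsilane F3. This allylboronate adds to aldehyde 23 without any added metal (toluene, 25–40 °C) through a closed six-membered boron transition state of the same anti/Felkin sense. Aqueous triethanolamine work-up releases 25.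

Step 22. The seven-membered ring closure may suffer from triflate reduction or oligomerisation. The fallback sets out from 30 and comes back at 33. Miyaura borylation (B2pin2, PdCl2(dppf), KOAc, dioxane, 80 °C) gives the alkenyl pinacolboronate alcohol F4 (30 with the triflate replaced by the dioxaborolanyl group). Dess–Martin oxidation gives the alkenyl pinacolboronate aldehyde F5. A [Rh(cod)OH]2-catalysed (monovalent rhodium) intramolecular 1,2-addition of the alkenylboronate to the aldehyde (dioxane–water, 60 °C, high dilution) then closes the ring to the alcohols 33, which continue through steps 23 and 24.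

**Further compounds**
F1 | step 3 | (S)-4-ethenyl-2-iodocyclopent-2-en-1-one | O=C1C(I)=C[C@H](C=C)C1
F2 | step 3 | (1S,4S)-4-ethenyl-2-iodocyclopent-2-en-1-ol | IC1=C[C@H](C=C)C[C@@H]1O
F3 | step 16 | tert-butyl{[(1S,4S)-4-ethenyl-2-[(4,4,5,5-tetramethyl-1,3,2-dioxaborolan-2-yl)methyl]cyclopent-2-en-1-yl]oxy}dimethylsilane | CC1(C)OB(CC2=C[C@H](C=C)C[C@@H]2O[Si](C)(C)C(C)(C)C)OC1(C)C
F4 | step 22 | alkenyl pinacolboronate alcohol (30 with OTf replaced by the dioxaborolanyl group) | C=C1[C@@H]([C@H](O[Si](C)(C)C(C)(C)C)[C@H]([C@H](C)[C@H](CC=C(C)C)OC(C)=O)CCO)[C@H](C(=C)B2OC(C)(C)C(C)(C)O2)C[C@@H]1O[Si](C)(C)C(C)(C)C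
F5 | step 22 | alkenyl pinacolboronate aldehyde (31 with OTf replaced by the dioxaborolanyl group) | C=C1[C@@H]([C@H](O[Si](C)(C)C(C)(C)C)[C@H]([C@H](C)[C@H](CC=C(C)C)OC(C)=O)CC=O)[C@H](C(=C)B2OC(C)(C)C(C)(C)O2)C[C@@H]1O[Si](C)(C)C(C)(C)C
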